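The route rests on cutting ring B at its C7=C8 alkene: C7 is an unsubstituted CH between the C6 methylene and C8, which carries only a methyl group, so ring-closing olefin metathesis between an allyl arm on C5 and an isopropenyl arm on C9 forms ring B in one operation. The precursor is a ring A cyclohexenone (C3 ketone, C4=C5 alkene) carrying both arms; its quaternary C10 and the C9 stereocentre come from one iridium-catalysed enolate allylation of a vinylogous ester, and the allyl arm from a Stork–Danheiser transposition. Reductive methylation, ketone reduction and Mitsunobu etherification with scopoletin finish the synthesis.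

Key step: step 8

Numbering: drimane numbering is used; ring A = C1–C5 and C10 (C3 bears OH, C4 the two methyls, C10 the angular methyl), ring B = C5–C10 (C8 bears the methyl, C9 the C11H2–O-aryl arm).
Remark: in step 4 the ligand enantiomer fixes C9; the face of the enolate (C10) is assumed to follow the sense drawn, by analogy with allylations of 2-alkyl cyclic ketone enolates under the same catalysis.

Step 1
Reactants: 1 3-ethoxy-2-methylcyclohex-2-en-1-one
Product: 4 3-ethoxy-2,6-dimethylcyclohex-2-en-1-one (racemic), via lithium enolate 3 (not isolated)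
Conditions: LiN(iPr)2, THF, −78 °C; then MeI, −78 → 0 °C
Reagents that add atoms: iodomethane (2), CI
Why: Stork–Danheiser α′-alkylation: kinetic deprotonation of the vinylogous ester occurs only at the α′ carbon (future C10), and the stereocentre formed is erased again when the enolate is regenerated in step 4.

Step 2
Reactants: 5 (E)-but-2-ene-1,4-diol
Product: 8 (E)-4-{[tri(propan-2-yl)silyl]oxy}but-2-en-1-ol, via sodium monoalkoxide 7 (not isolated)
Conditions: NaH (1 equiv), THF, 0 °C → rt; then TIPSCl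
Reagents that add atoms: chlorotri(propan-2-yl)silane (6), CC(C)[Si](Cl)(C(C)C)C(C)C
Why: Monosilylation of a symmetric diol: one equivalent of NaH gives the sparingly soluble monoalkoxide, which is O-silylated faster than it equilibrates to the dialkoxide.

Step 3
Reactants: 8 (E)-4-{[tri(propan-2-yl)silyl]oxy}but-2-en-1-ol
Product: 10 methyl (E)-4-{[tri(propan-2-yl)silyl]oxy}but-2-en-1-yl carbonate
Conditions: ClCO2Me, pyridine, CH2Cl2, 0 °C
Reagents that add atoms: methyl chloroformate (9), COC(=O)Cl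
Why: O-acylation of the primary allylic alcohol gives the allylic carbonate, the leaving group needed to form the allyliridium intermediate.

Step 4
Reactants: 4 3-ethoxy-2,6-dimethylcyclohex-2-en-1-one (racemic); 10 methyl (E)-4-{[tri(propan-2-yl)silyl]oxy}but-2-en-1-yl carbonate
Product: 12 (6R)-3-ethoxy-2,6-dimethyl-6-[(2R)-1-{[tri(propan-2-yl)silyl]oxy}but-3-en-2-yl]cyclohex-2-en-1-one, via barium enolate 11 (not isolated)
Conditions: Ba[N(SiMe3)2]2 (0.5 equiv), THF, −78 °C; then 10, [Ir(cod)Cl]2 (2 mol %), BINOL-derived N,N-bis(1-phenylethyl)phosphoramidite (4 mol %, enantiomer that delivers 2R, pre-activated with n-PrNH2), THF, 0 °C → rt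
Reagents that add atoms: none
Why: Iridium-catalysed asymmetric allylic alkylation: the achiral tetrasubstituted enolate attacks the more substituted terminus of the (π-allyl)iridium complex anti to the metal, so the chiral phosphoramidite fixes C9 and the preferred open approach of the enolate face fixes the quaternary C10, a vicinal quaternary/tertiary construction known for barium enolates of 2-substituted cyclic ketones.

Step 5
Reactants: 12 (6R)-3-ethoxy-2,6-dimethyl-6-[(2R)-1-{[tri(propan-2-yl)silyl]oxy}but-3-en-2-yl]cyclohex-2-en-1-one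
Product: 13 (6R)-3-ethoxy-2,6-dimethyl-6-[(2R)-3-oxo-1-{[tri(propan-2-yl)silyl]oxy}butan-2-yl]cyclohex-2-en-1-one
Conditions: PdCl2 (10 mol %), CuCl, O2 (1 atm), DMF/H2O, rt
Reagents that add atoms: water, O
Why: Tsuji–Wacker oxidation: Markovnikov hydroxypalladation of the only monosubstituted alkene gives the methyl ketone (future C8 and its methyl), while the tetrasubstituted push–pull enol ether is inert and no stereocentre is touched.

Step 6
Reactants: 13 (6R)-3-ethoxy-2,6-dimethyl-6-[(2R)-3-oxo-1-{[tri(propan-2-yl)silyl]oxy}butan-2-yl]cyclohex-2-en-1-one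
Product: 15 (6R)-3-ethoxy-2,6-dimethyl-6-[(2R)-3-methyl-1-{[tri(propan-2-yl)silyl]oxy}but-3-en-2-yl]cyclohex-2-en-1-one
Conditions: Ph3PCH3Br, NaN(SiMe3)2, THF, 0 °C → rt
Reagents that add atoms: methyltriphenylphosphonium bromide (14), C[P+](c1ccccc1)(c1ccccc1)c1ccccc1.[Br-]
Why: Wittig methylenation: the non-stabilised ylide adds to the methyl ketone far faster than to the deactivated vinylogous ester carbonyl, and the hindered C9–H is deprotonated too slowly for epimerisation or β-elimination of the silyloxy group to compete.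

Step 7
Reactants: 15 (6R)-3-ethoxy-2,6-dimethyl-6-[(2R)-3-methyl-1-{[tri(propan-2-yl)silyl]oxy}but-3-en-2-yl]cyclohex-2-en-1-one
Product: 18 (4R)-2,4-dimethyl-4-[(2R)-3-methyl-1-{[tri(propan-2-yl)silyl]oxy}but-3-en-2-yl]-3-(prop-2-en-1-yl)cyclohex-2-en-1-one, via magnesium alkoxide adduct 17 (not isolated)
Conditions: CH2=CHCH2MgBr, THF, 0 °C; then 1 M HCl, THF, rt
Reagents that add atoms: allylmagnesium bromide (16), C=CC[Mg]Br; water, O
Why: Stork–Danheiser 1,3-carbonyl transposition: the allyl Grignard reagent adds 1,2 to the hindered C5 carbonyl through a six-membered transition state, and acid hydrolysis of the enol ether followed by loss of water gives the C3 ketone and the C4=C5 alkene, destroying the carbinol stereocentre of 17.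

Step 8
Reactants: 18 (4R)-2,4-dimethyl-4-[(2R)-3-methyl-1-{[tri(propan-2-yl)silyl]oxy}but-3-en-2-yl]-3-(prop-2-en-1-yl)cyclohex-2-en-1-one
Product: 19 (4aR,5R)-1,4a,6-trimethyl-5-({[tri(propan-2-yl)silyl]oxy}methyl)-4,4a,5,8-tetrahydronaphthalen-2(3H)-one
Conditions: RuCl2(=CHPh)(PCy3)(H2IMes) (second-generation Grubbs catalyst, 5 mol %), CH2Cl2 (0.005 M), 40 °C
Reagents that add atoms: none
Why: The ruthenium alkylidene first engages the unhindered terminal alkene of the C5 allyl arm, and the resulting C7 alkylidene undergoes intramolecular [2+2] cycloaddition and cycloreversion with the isopropenyl alkene at C8, forming the C7=C8 bond. The closest known reaction type is ring-closing olefin metathesis of a monosubstituted/1,1-disubstituted diene pair to a trisubstituted cyclohexene. Ring B closes as a six-membered ring with an endocyclic double bond, onto a planar C5 whose enone holds the allyl arm close to the C9 substituent. No stereocentre is created, and C9 and C10 are untouched because neither acid nor base is present. The step needs chemoselectivity for the two terminal alkenes over the tetrasubstituted, electron-poor C4=C5 alkene, which is inert to the catalyst, and cyclisation over dimerisation, secured by high dilution and the quaternary C10 (gem-dialkyl effect). Loss of ethene makes the closure irreversible.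

Step 9
Reactants: 19 (4aR,5R)-1,4a,6-trimethyl-5-({[tri(propan-2-yl)silyl]oxy}methyl)-4,4a,5,8-tetrahydronaphthalen-2(3H)-one
Product: 21 (4aS,5R,8aR)-1,1,4a,6-tetramethyl-5-({[tri(propan-2-yl)silyl]oxy}methyl)-3,4,4a,5,8,8a-hexahydronaphthalen-2(1H)-one, via lithium enolate 20 (not isolated)
Conditions: Li, NH3/THF, t-BuOH (1 equiv), −78 °C; then MeI, −78 → −33 °C
Reagents that add atoms: iodomethane (2), CI
Why: Birch-type reductive alkylation of an enone: electron transfer gives a C5 carbanion that is protonated axially on the face opposite the C10 methyl (trans ring fusion, C5–H α), and the regiodefined enolate is C-methylated at C4 to the gem-dimethyl ketone while the isolated C7=C8 alkene and the silyl ether are not reduced.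

Step 10
Reactants: 21 (4aS,5R,8aR)-1,1,4a,6-tetramethyl-5-({[tri(propan-2-yl)silyl]oxy}methyl)-3,4,4a,5,8,8a-hexahydronaphthalen-2(1H)-one
Product: 22 (2R,4aS,5R,8aR)-1,1,4a,6-tetramethyl-5-({[tri(propan-2-yl)silyl]oxy}methyl)-1,2,3,4,4a,5,8,8a-octahydronaphthalen-2-ol
Conditions: LiBH(s-Bu)3, THF, −78 °C; aqueous work-up
Reagents that add atoms: none
Why: Bulky-hydride reduction: LiBH(s-Bu)3 attacks the C3 ketone of the rigid trans-decalin along the equatorial trajectory and should give the axial 3α alcohol (trans to the C10 methyl), the known outcome for 4,4-dimethyl-3-keto decalins.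

Step 11
Reactants: 22 (2R,4aS,5R,8aR)-1,1,4a,6-tetramethyl-5-({[tri(propan-2-yl)silyl]oxy}methyl)-1,2,3,4,4a,5,8,8a-octahydronaphthalen-2-ol
Product: 23 (2R,4aS,5R,8aR)-5-(hydroxymethyl)-1,1,4a,6-tetramethyl-1,2,3,4,4a,5,8,8a-octahydronaphthalen-2-ol
Conditions: Bu4NF, THF, rt
Reagents that add atoms: none
Why: Fluoride-mediated desilylation frees the primary C11 alcohol without affecting the alkene or any stereocentre.

Step 12
Reactants: 23 (2R,4aS,5R,8aR)-5-(hydroxymethyl)-1,1,4a,6-tetramethyl-1,2,3,4,4a,5,8,8a-octahydronaphthalen-2-ol; 24 scopoletin (7-hydroxy-6-methoxy-2H-chromen-2-one)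
Product: 25 7-{[(1R,4aR,6R,8aS)-6-hydroxy-2,5,5,8a-tetramethyl-1,4,4a,5,6,7,8,8a-octahydronaphthalen-1-yl]methoxy}-6-methoxy-2H-chromen-2-one (target)
Conditions: PPh3, DIAD, THF, 0 °C → rt
Reagents that add atoms: none
Why: Mitsunobu etherification: the acidic 7-hydroxycoumarin displaces the activated primary C11 alcohol by SN2, while the axial secondary C3 alcohol next to the gem-dimethyl carbon is too hindered to be activated and no stereocentre is involved.

Compound list
1 | 3-ethoxy-2-methylcyclohex-2-en-1-one | CCOC1=C(C)C(=O)CCC1 | starting material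
2 | iodomethane | CI | starting material
3 | lithium 5-ethoxy-6-methylcyclohexa-1,5-dien-1-olate | [Li+].CCOC1=C(C)C([O-])=CCC1 | intermediate
4 | 3-ethoxy-2,6-dimethylcyclohex-2-en-1-one (racemic) | CCOC1=C(C)C(=O)C(C)CC1 | intermediate
5 | (E)-but-2-ene-1,4-diol | OC/C=C/CO | starting material
6 | chlorotri(propan-2-yl)silane | CC(C)[Si](Cl)(C(C)C)C(C)C | starting material
7 | sodium (E)-4-hydroxybut-2-en-1-olate | [Na+].[O-]C/C=C/CO | intermediate
8 | (E)-4-{[tri(propan-2-yl)silyl]oxy}but-2-en-1-ol | OC/C=C/CO[Si](C(C)C)(C(C)C)C(C)C | intermediate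
9 | methyl chloroformate | COC(=O)Cl | starting material
10 | methyl (E)-4-{[tri(propan-2-yl)silyl]oxy}but-2-en-1-yl carbonate | COC(=O)OC/C=C/CO[Si](C(C)C)(C(C)C)C(C)C | intermediate
11 | barium bis(5-ethoxy-2,6-dimethylcyclohexa-1,5-dien-1-olate) | [Ba+2].CCOC1=C(C)C([O-])=C(C)CC1.CCOC1=C(C)C([O-])=C(C)CC1 | intermediate
12 | (6R)-3-ethoxy-2,6-dimethyl-6-[(2R)-1-{[tri(propan-2-yl)silyl]oxy}but-3-en-2-yl]cyclohex-2-en-1-one | CCOC1=C(C)C(=O)[C@@](C)([C@H](CO[Si](C(C)C)(C(C)C)C(C)C)C=C)CC1 | intermediate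
13 | (6R)-3-ethoxy-2,6-dimethyl-6-[(2R)-3-oxo-1-{[tri(propan-2-yl)silyl]oxy}butan-2-yl]cyclohex-2-en-1-one | CCOC1=C(C)C(=O)[C@@](C)([C@H](CO[Si](C(C)C)(C(C)C)C(C)C)C(C)=O)CC1 | intermediate
14 | methyltriphenylphosphonium bromide | C[P+](c1ccccc1)(c1ccccc1)c1ccccc1.[Br-] | starting material
15 | (6R)-3-ethoxy-2,6-dimethyl-6-[(2R)-3-methyl-1-{[tri(propan-2-yl)silyl]oxy}but-3-en-2-yl]cyclohex-2-en-1-one | CCOC1=C(C)C(=O)[C@@](C)([C@H](CO[Si](C(C)C)(C(C)C)C(C)C)C(C)=C)CC1 | intermediate
16 | allylmagnesium bromide | C=CC[Mg]Br | starting material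
17 | bromomagnesium (6R)-3-ethoxy-2,6-dimethyl-6-[(2R)-3-methyl-1-{[tri(propan-2-yl)silyl]oxy}but-3-en-2-yl]-1-(prop-2-en-1-yl)cyclohex-2-en-1-olate (both carbinol epimers) | CCOC1=C(C)C(CC=C)(O[Mg]Br)[C@@](C)([C@H](CO[Si](C(C)C)(C(C)C)C(C)C)C(C)=C)CC1 | intermediate
18 | (4R)-2,4-dimethyl-4-[(2R)-3-methyl-1-{[tri(propan-2-yl)silyl]oxy}but-3-en-2-yl]-3-(prop-2-en-1-yl)cyclohex-2-en-1-one | C=CCC1=C(C)C(=O)CC[C@]1(C)[C@H](CO[Si](C(C)C)(C(C)C)C(C)C)C(C)=C | intermediate
19 | (4aR,5R)-1,4a,6-trimethyl-5-({[tri(propan-2-yl)silyl]oxy}methyl)-4,4a,5,8-tetrahydronaphthalen-2(3H)-one | O=C1CC[C@]2(C)[C@H](CO[Si](C(C)C)(C(C)C)C(C)C)C(C)=CCC2=C1C | intermediate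
20 | lithium (4aS,5R,8aR)-1,4a,6-trimethyl-5-({[tri(propan-2-yl)silyl]oxy}methyl)-3,4,4a,5,8,8a-hexahydronaphthalen-2-olate | [Li+].[O-]C1=C(C)[C@@H]2CC=C(C)[C@@H](CO[Si](C(C)C)(C(C)C)C(C)C)[C@@]2(C)CC1 | intermediate
21 | (4aS,5R,8aR)-1,1,4a,6-tetramethyl-5-({[tri(propan-2-yl)silyl]oxy}methyl)-3,4,4a,5,8,8a-hexahydronaphthalen-2(1H)-one | O=C1CC[C@]2(C)[C@H](CO[Si](C(C)C)(C(C)C)C(C)C)C(C)=CC[C@H]2C1(C)C | intermediate
22 | (2R,4aS,5R,8aR)-1,1,4a,6-tetramethyl-5-({[tri(propan-2-yl)silyl]oxy}methyl)-1,2,3,4,4a,5,8,8a-octahydronaphthalen-2-ol | O[C@@H]1CC[C@]2(C)[C@H](CO[Si](C(C)C)(C(C)C)C(C)C)C(C)=CC[C@H]2C1(C)C | intermediate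
23 | (2R,4aS,5R,8aR)-5-(hydroxymethyl)-1,1,4a,6-tetramethyl-1,2,3,4,4a,5,8,8a-octahydronaphthalen-2-ol | O[C@@H]1CC[C@]2(C)[C@H](CO)C(C)=CC[C@H]2C1(C)C | intermediate
24 | scopoletin (7-hydroxy-6-methoxy-2H-chromen-2-one) | COc1cc2ccc(=O)oc2cc1O | starting material
25 | 7-{[(1R,4aR,6R,8aS)-6-hydroxy-2,5,5,8a-tetramethyl-1,4,4a,5,6,7,8,8a-octahydronaphthalen-1-yl]methoxy}-6-methoxy-2H-chromen-2-one | COc1cc2ccc(=O)oc2cc1OC[C@@H]1C(C)=CC[C@H]2C(C)(C)[C@H](O)CC[C@]12C | target

Total step count: 12. Longest linear sequence: 11 steps (from 5 through steps 2, 3 and 4–12); 10 steps from 1.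

Steps most likely to fail

1. Step 4. The facial selectivity of the tetrasubstituted barium enolate toward the allyliridium intermediate may be low or of the opposite sense, so that C10 forms in the wrong relationship to C9; linear attack may also compete. Fallback: the C9/C10 relationship is corrected by epimerisation instead of being set in one event. Setting out from 4 and 10, the allylation is run with the mirror-image ligand, chosen so that C10 has the required configuration in the then favoured diastereomer, the C9 epimer (6R)-3-ethoxy-2,6-dimethyl-6-[(2S)-1-{[tri(propan-2-yl)silyl]oxy}but-3-en-2-yl]cyclohex-2-en-1-one F1. Wacker oxidation as in step 5 gives the epimeric methyl ketone (6R)-3-ethoxy-2,6-dimethyl-6-[(2S)-3-oxo-1-{[tri(propan-2-yl)silyl]oxy}butan-2-yl]cyclohex-2-en-1-one F2, in which C9 is α to the ketone and is equilibrated with DBU in toluene at 60 °C. Compound 13 is separated, F2 is recycled, and the route is rejoined at 13.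

2. Step 8. Closure onto the hindered 1,1-disubstituted alkene next to the quaternary centre may be slow, letting olefin isomerisation or dimerisation through the allyl arm take over. Fallback: the same C7=C8 bond is made by carbonyl coupling instead of metathesis. Setting out from 18, reductive methylation under the conditions of step 9 gives the monocyclic ketone (3R,4S)-2,2,4-trimethyl-4-[(2R)-3-methyl-1-{[tri(propan-2-yl)silyl]oxy}but-3-en-2-yl]-3-(prop-2-en-1-yl)cyclohexan-1-one F3. LiBH(s-Bu)3 reduction gives the axial alcohol (1R,3R,4S)-2,2,4-trimethyl-4-[(2R)-3-methyl-1-{[tri(propan-2-yl)silyl]oxy}but-3-en-2-yl]-3-(prop-2-en-1-yl)cyclohexan-1-ol F4. Ozonolysis of both terminal alkenes (O3, CH2Cl2/MeOH, −78 °C; Me2S) gives the keto aldehyde F5 (C7 aldehyde on the C5 arm, C8 methyl ketone on C9, stereocentres unchanged). Intramolecular McMurry coupling (TiCl3, Zn–Cu, DME, reflux) then closes ring B and rejoins the route at 22.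

3. Step 9. Protonation of C5 may occur on the wrong face (cis ring fusion), or base may conjugate the skipped dienone before it is reduced. Fallback: C5 is set by conjugate addition on the monocycle instead of by protonation on the bicycle. Setting out from 15, i-Bu2AlH (CH2Cl2, −78 °C) followed by 1 M HCl gives the enone (4S)-2,4-dimethyl-4-[(2R)-3-methyl-1-{[tri(propan-2-yl)silyl]oxy}but-3-en-2-yl]cyclohex-2-en-1-one F6. Copper-mediated conjugate addition (CH2=CHCH2MgBr, CuBr·SMe2, Me3SiCl, THF, −78 °C) delivers the allyl group to C5 anti to the bulky C9 side chain and gives the trimethylsilyl enol ether F7. MeLi then MeI gives the same monocyclic ketone F3 as in the fallback to step 8. Ring-closing metathesis of F3 under the conditions of step 8 rejoins the route at 21.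

Further compounds
F1 | step 4 | (6R)-3-ethoxy-2,6-dimethyl-6-[(2S)-1-{[tri(propan-2-yl)silyl]oxy}but-3-en-2-yl]cyclohex-2-en-1-one | CCOC1=C(C)C(=O)[C@@](C)([C@@H](CO[Si](C(C)C)(C(C)C)C(C)C)C=C)CC1
F2 | step 4 | (6R)-3-ethoxy-2,6-dimethyl-6-[(2S)-3-oxo-1-{[tri(propan-2-yl)silyl]oxy}butan-2-yl]cyclohex-2-en-1-one | CCOC1=C(C)C(=O)[C@@](C)([C@@H](CO[Si](C(C)C)(C(C)C)C(C)C)C(C)=O)CC1
F3 | step 8 | (3R,4S)-2,2,4-trimethyl-4-[(2R)-3-methyl-1-{[tri(propan-2-yl)silyl]oxy}but-3-en-2-yl]-3-(prop-2-en-1-yl)cyclohexan-1-one | O=C1CC[C@](C)([C@H](CO[Si](C(C)C)(C(C)C)C(C)C)C(C)=C)[C@@H](CC=C)C1(C)C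
F4 | step 8 | (1R,3R,4S)-2,2,4-trimethyl-4-[(2R)-3-methyl-1-{[tri(propan-2-yl)silyl]oxy}but-3-en-2-yl]-3-(prop-2-en-1-yl)cyclohexan-1-ol | O[C@@H]1CC[C@](C)([C@H](CO[Si](C(C)C)(C(C)C)C(C)C)C(C)=C)[C@@H](CC=C)C1(C)C
F5 | step 8 | keto aldehyde from double ozonolysis of F4 (2-oxoethyl arm on C5, 3-oxobutan-2-yl arm on C10, stereocentres as in F4) | O[C@@H]1CC[C@](C)([C@H](CO[Si](C(C)C)(C(C)C)C(C)C)C(C)=O)[C@@H](CC=O)C1(C)C
F6 | step 9 | (4S)-2,4-dimethyl-4-[(2R)-3-methyl-1-{[tri(propan-2-yl)silyl]oxy}but-3-en-2-yl]cyclohex-2-en-1-one | C1=C(C)C(=O)CC[C@]1(C)[C@H](CO[Si](C(C)C)(C(C)C)C(C)C)C(C)=C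
F7 | step 9 | trimethylsilyl enol ether of the conjugate allyl adduct of F6 (C3–O–SiMe3, C3=C4, allyl on C5 cis to the C10 methyl) | C[Si](C)(C)OC1=C(C)[C@H](CC=C)[C@](C)(CC1)[C@H](CO[Si](C(C)C)(C(C)C)C(C)C)C(C)=C
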